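## Structural features

The target is a depside: two benzene rings joined by an aryl ester, in which the carboxyl carbon of ring A (2,4-dimethoxy-6-pentylbenzoyl) is bound to the C4 oxygen of ring B (2-heptyl-6-methoxybenzoic acid). Both rings are 1,2,3,5-tetrasubstituted, and in each the carbonyl carbon sits between an n-alkyl chain and a methoxy group. Ring A carries pentyl and a second methoxy group at C4; ring B carries heptyl and the ester oxygen at C4. There is no stereocenter and no ring apart from the two arenes. The fragile element is the aryl ester link, which hydroxide, alkoxide or any hard nucleophile would cleave, so the free acid of ring B must be released under neutral conditions. Both electron-rich, doubly ortho-substituted benzoic acids are also liable to protodecarboxylation in hot acid. The real difficulty is twofold: placing a carbonyl carbon between two ortho substituents on each ring with full regiocontrol, and acylating a phenol with so hindered an acid. The key step uses the fact that in ring A C1 (carboxyl) and C6 (pentyl) are adjacent while C1 also adjoins the C2 methoxy group. That is the pattern produced when a carbon nucleophile and then a carbon electrophile add across the C1–C6 triple bond of an aryne with methoxy at C2.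

## Logic of the disconnections

18 ⇒ 17. The O–CH2 bond of a benzyl ester on ring B is cut. The acid is kept masked until the end because the only deprotection that leaves the aryl ester untouched is neutral hydrogenolysis. This costs one step and demands only that nothing else in 17 is reducible, which holds.

17 ⇒ 6 + 15. The C(=O)–O bond between the rings is cut. This is the one heteroatom bond in the skeleton, and it divides the molecule into two arenes of similar size that can be made separately. The forward step must acylate a phenol with a 2,6-disubstituted acid. This is met by ionising the acid through 16 to an acylium ion, which has no tetrahedral intermediate to be crowded.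

6 ⇒ 1 + 2 (key disconnection). Two adjacent ring–carbon bonds are cut together, C6–pentyl and C1–carboxyl. The tetrasubstituted ring A then falls back to a symmetrical bought fluoroarene, a bought Grignard reagent and a carboxylation. The forward step must lithiate 1 between fluorine and methoxy to give 3, form aryne 4, add 2 at the aryne carbon remote from methoxy to give 5, and trap 5 with the one-carbon electrophile. Both regiochemical choices are set by the substituents already in 1.

15 ⇒ 14. The benzyl O–C bond of the ester is cut. The benzyl group is placed on the carboxylate and not on the phenol because a weak base ionises only the acid. The forward step must be a chemoselective O-alkylation of a carboxylate beside a free phenol.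

14 ⇒ 12 (through 13). The ester methyl and the acetal on the C4 oxygen are removed. Both are taken off in one operation, the first by hydroxide and the second by the acid of the work-up. The acetal must therefore survive hot base and leave in cold dilute acid, which a tetrahydropyranyl ether does.

12 ⇒ 9 + 10. The first C–C bond of the heptyl chain (benzylic carbon to the next carbon) is cut. The methyl group ortho to the ester in 9 is acidified by that ester, so the chain is built by lateral lithiation to 11 and SN2 alkylation with 10. The forward step must avoid attack of 11 on the ester of unreacted 9.

9 ⇒ 8 ⇒ 7. Two O–C bonds are cut, the methyl ether at C2 and the acetal at C4. The two hydroxyls of 7 differ because the C2 hydroxyl is hydrogen-bonded to the ester carbonyl. The free C4 hydroxyl is therefore masked first and the chelated one methylated second. This takes ring B back to a bought compound that already has the carbonyl, both oxygens and the benzylic carbon in place.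

## Other disconnections considered

Alternative 1: The cut dismantles ring B completely. With C1 as the carbon bearing the benzyl ester, C2 methoxy, C4 hydroxyl and C6 heptyl, the bonds C1–C6, C1–C2, C3–C4 and C4–C5 are made in one operation.
- Forward step: light drives a Wolff rearrangement of the diazo keto ester A1 (benzyl 2-diazo-4-methylidene-3-oxoundecanoate), in which the heptyl-bearing alkenyl group migrates to the diazo carbon. The ester-substituted vinylketene adds methoxyethyne A2 in a [2+2] sense, the unsubstituted alkyne carbon bonding to the ketene carbonyl carbon. Four-electron ring opening, six-electron ring closure and tautomerisation then give A3, benzyl 2-heptyl-4-hydroxy-6-methoxybenzoate, which is the same compound as 15.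
- In its favour: the substitution pattern is fixed by the mechanism, the benzyl ester is present from the start, and the C4 phenol emerges free.
- Against it here: A2 is a very volatile, unstable ynol ether that must be prepared and used at once. A1 combines a diazo group with a polymerisable 1,1-disubstituted enone. The ester-bearing ketene can dimerise or be intercepted, and a photoreactor is needed. The step also does nothing for ring A or for the hindered ester link.
- Comparison: this alternative concerns ring B, which the chosen plan makes from 7 in five steps of routine phenol and ester chemistry. A3 would need about three steps to A1 plus the preparation of A2, so step economy is roughly equal. On protecting-group economy and on certainty of the ring B substitution pattern the alternative is the better plan, since it needs no protecting group and no ester exchange. On mechanism it is a four-stage pericyclic cascade with more points of failure than a series of SN2 and acid–base steps, and it uses a diazo compound where the chosen plan uses only stock reagents. It is compatible with the aryne step for ring A, so the choice for ring B is one of risk, not of logic.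

Alternative 2: The cuts are the ester O–C(=O) bond and the ring A C1–C6 bond, which reduces ring A to a linear polyketide chain masked as the dioxinone A4 (6-(2,4-dioxononyl)-2,2-dimethyl-4H-1,3-dioxin-4-one).
- Forward step: heating A4 with the ring B phenol A3 causes cycloreversion of the dioxinone to an acylketene, which adds the phenol O–H to give the triketo aryl ester A5 (benzyl 2-heptyl-6-methoxy-4-(3,5,7-trioxododecanoyloxy)benzoate). Base then acid closes ring A by aldol condensation of chain C2 onto the C7 ketone, and dehydration and enolisation give A6, benzyl 4-(2,4-dihydroxy-6-pentylbenzoyloxy)-2-heptyl-6-methoxybenzoate.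
- In its favour: the ester bond is made by adding a phenol to a ketene under neutral thermal conditions before ring A exists, so the steric problem of a doubly ortho-substituted acid never arises. The sequence is convergent and follows the biosynthetic fold.
- Against it here: ring A arrives with two free hydroxyls, whereas the target needs both methylated. The C2 hydroxyl of A6 is chelated to the depside carbonyl, and the base and alkylating agent needed to methylate it put the aryl ester at risk. In A5 the aryloxide is a good leaving group, so lactonisation to a hydroxypyrone with loss of A3 can compete with the aldol closure. A4 itself takes several steps from a simple dioxinone.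
- Comparison: on structure, the chosen plan carries both ring A methoxy groups in from 1 and needs no late methylation. On mechanism, a polar aldol cascade stands against an aryne carbometalation. On step economy the alternative is longer by two or three steps, since ring B (A3, the same as 15) is needed in both plans. The alternative is the better plan for the ester-forming event itself, which is less hindered than step 7, and it would be the plan of choice for a congener with free ring A hydroxyls.

Alternative 3: The cuts are the ring A C3–C4 and C5–C6 bonds. C4 and C5 come from the ketene acetal A8 (1,1-dimethoxyethene) and the other four ring carbons from the pyrone A7 (methyl 4-methoxy-2-oxo-6-pentyl-2H-pyran-5-carboxylate).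
- Forward step: an inverse-demand Diels–Alder reaction across pyrone C3 and C6, with the nucleophilic CH2 of A8 bonding to the pentyl-bearing C6 and the acetal carbon to C3. The bridging lactone is then extruded as a gas and one methoxy group of the acetal is eliminated, leaving the arene A9, methyl 2,4-dimethoxy-6-pentylbenzoate.
- In its favour: everything is thermal, no organometallic reagent or low temperature is needed, and the regiochemistry follows from the polarisation of both partners. A7 should be reachable in two or three steps from bulk acyclic esters.
- Against it here: the 4-methoxy group makes A7 a less electron-poor diene, so forcing temperatures are likely, under which A8 polymerises or hydrolyses. A9 is the methyl ester of a doubly ortho-substituted acid and still needs a hot saponification to reach 6. About four steps are spent where the chosen plan needs one.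
- Comparison: both plans converge on 6 and share the same end-game, so they differ only in how ring A is made. On step economy the aryne plan is clearly shorter. On regiochemical certainty the two are equal. On operational robustness and scale the alternative is the better plan, because it has no low-temperature lithiation, no ambiguity about the site of metalation and no risk of a butyl homologue. On structure, the aryne plan delivers the free acid directly, which is what step 7 consumes.

Key step: step 1

Remark on the chemistry: the structures of the plan were checked against the target and need no correction. The only stereocenter that appears anywhere is the acetal carbon of the tetrahydropyranyl ether in 8, 9 and 11–13, which is racemic and is removed in step 5.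

## Route

Step 1
Reactants: 1 1-fluoro-3,5-dimethoxybenzene; 2 pentylmagnesium bromide
Product: 6 2,4-dimethoxy-6-pentylbenzoic acid, via 2-fluoro-4,6-dimethoxyphenyllithium 3 (not isolated), via 3,5-dimethoxybenzyne 4 (not isolated), via 2,4-dimethoxy-6-pentylphenylmagnesium bromide 5 (not isolated)
Conditions: n-BuLi (0.97 equiv), THF, −78 °C; 2 (2.5 equiv), −78 °C → rt; CO2 (dry gas), −20 °C → rt; 1 M HCl
Reagents that add atoms: carbon dioxide, O=C=O
Why: Directed ortho-lithiation of 1 should occur at the C–H flanked by fluorine and methoxy (fluorine is the stronger acidifier and the two such sites are equivalent by symmetry) to give 3; a slight deficit of n-BuLi is used so that no butyl nucleophile remains to give a homologue. On warming in the presence of excess 2, 3 loses LiF to form aryne 4. The methoxy group next to the triple bond withdraws inductively and distorts the aryne, so the remote carbon (ring A C6) is the flatter and more electrophilic one; pentyl adds there and the carbanion develops at C1 beside oxygen, where it is stabilised inductively and by coordination to magnesium, giving 5. Carboxylation of 5 then places the carboxyl between pentyl and methoxy, so both new C–C bonds (C6–pentyl and C1–carboxyl) are made in one flask. The closest known reaction type is lithiation of a 3-fluoroanisole, carbomagnesiation of the derived 3-methoxyaryne with a Grignard reagent and electrophilic trapping of the ortho-methoxy arylmagnesium; alkyl Grignard reagents are used less often than aryl ones but follow the same path. No ring is closed and no stereocenter is formed. Two selectivities are needed: the site of lithiation, secured by fluorine, and the site of attack on 4, secured by the adjacent methoxy group; capture of 4 by 3 is suppressed by the excess of 2.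

Step 2
Reactants: 7 methyl orsellinate (methyl 2,4-dihydroxy-6-methylbenzoate)
Product: 8 methyl 2-hydroxy-6-methyl-4-(tetrahydro-2H-pyran-2-yloxy)benzoate (racemic acetal)
Conditions: 3,4-dihydro-2H-pyran (1.3 equiv), PPTS (5 mol %), CH2Cl2, rt
Reagents that add atoms: 3,4-dihydro-2H-pyran, C1=COCCC1
Why: Acid-catalysed addition of a phenol to an enol ether (tetrahydropyranyl acetal formation); the C4 hydroxyl is free whereas the C2 hydroxyl is hydrogen-bonded to and shielded by the ester, so mono-protection at C4 is expected; the acetal carbon forms as a racemate and is removed later.

Step 3
Reactants: 8 methyl 2-hydroxy-6-methyl-4-(tetrahydro-2H-pyran-2-yloxy)benzoate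
Product: 9 methyl 2-methoxy-6-methyl-4-(tetrahydro-2H-pyran-2-yloxy)benzoate
Conditions: MeI, K2CO3, DMF, 40 °C
Reagents that add atoms: iodomethane, CI
Why: Williamson O-methylation of the remaining chelated phenol; the dipolar solvent breaks the hydrogen bond, and the acetal and the hindered ester are inert to K2CO3.

Step 4
Reactants: 9 methyl 2-methoxy-6-methyl-4-(tetrahydro-2H-pyran-2-yloxy)benzoate; 10 1-bromohexane
Product: 12 methyl 2-heptyl-6-methoxy-4-(tetrahydro-2H-pyran-2-yloxy)benzoate, via lateral lithio ester 11 (not isolated)
Conditions: LiN(iPr)2 (1.15 equiv), THF, −78 °C (9 added to the base); 10, DMPU, −78 → 0 °C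
Reagents that add atoms: none
Why: Lateral (benzylic) lithiation of an ortho-toluate gives the dienolate-type anion 11, which is alkylated at carbon by the primary bromide (SN2), extending methyl to heptyl; adding 9 slowly to the amide base at −78 °C keeps 11 away from unreacted ester, and the two ortho substituents shield the ester carbonyl.

Step 5
Reactants: 12 methyl 2-heptyl-6-methoxy-4-(tetrahydro-2H-pyran-2-yloxy)benzoate
Product: 14 2-heptyl-4-hydroxy-6-methoxybenzoic acid, via potassium carboxylate 13 (not isolated)
Conditions: KOH, DMSO/H2O (4:1), 90 °C; then 2 M HCl, THF, 0 °C → rt
Reagents that add atoms: potassium hydroxide, [K+].[OH-]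
Why: Saponification of a doubly ortho-substituted methyl ester needs hot hydroxide in a dipolar solvent, which the base-stable acetal survives, giving 13; acidification then hydrolyses the aryl tetrahydropyranyl acetal through its oxocarbenium ion in the same work-up, and the low temperature guards the electron-rich acid against protodecarboxylation.

Step 6
Reactants: 14 2-heptyl-4-hydroxy-6-methoxybenzoic acid
Product: 15 benzyl 2-heptyl-4-hydroxy-6-methoxybenzoate
Conditions: BnBr (1.05 equiv), KHCO3, DMF, rt
Reagents that add atoms: benzyl bromide, BrCc1ccccc1
Why: Chemoselective SN2 O-alkylation of a carboxylate; hydrogencarbonate ionises only the carboxylic acid and not the phenol, and alkylation at the carboxylate oxygen is not hindered by the two ortho substituents.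

Step 7
Reactants: 6 2,4-dimethoxy-6-pentylbenzoic acid; 15 benzyl 2-heptyl-4-hydroxy-6-methoxybenzoate
Product: 17 benzyl 4-(2,4-dimethoxy-6-pentylbenzoyloxy)-2-heptyl-6-methoxybenzoate, via mixed trifluoroacetic anhydride 16 (not isolated)
Conditions: (CF3CO)2O, toluene, 0 °C → rt
Reagents that add atoms: none
Why: Trifluoroacetic anhydride esterification, the classical depside coupling: the electron-rich, doubly ortho-substituted acid gives mixed anhydride 16, which ionises readily to a linear acylium ion that escapes the steric block on tetrahedral pathways and is captured by the only free hydroxyl, the C4 phenol of 15.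

Step 8
Reactants: 17 benzyl 4-(2,4-dimethoxy-6-pentylbenzoyloxy)-2-heptyl-6-methoxybenzoate
Product: 18 4-(2,4-dimethoxy-6-pentylbenzoyloxy)-2-heptyl-6-methoxybenzoic acid (CNP0206304.0)
Conditions: H2 (1 atm), 10% Pd/C, EtOAc, rt
Reagents that add atoms: none
Why: Catalytic hydrogenolysis of a benzyl ester under neutral conditions; the aryl ester link, the methoxy groups and both arenes are inert, so the ring B acid is released without cleaving the depside bond.

## Compound list

1 | 1-fluoro-3,5-dimethoxybenzene | COc1cc(F)cc(OC)c1 | starting material
2 | pentylmagnesium bromide | CCCCC[Mg]Br | starting material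
3 | 2-fluoro-4,6-dimethoxyphenyllithium | [Li]c1c(F)cc(OC)cc1OC | intermediate (not isolated)
4 | 3,5-dimethoxybenzyne | COC1=CC(OC)=CC#C1 | intermediate (not isolated)
5 | 2,4-dimethoxy-6-pentylphenylmagnesium bromide | CCCCCc1cc(OC)cc(OC)c1[Mg]Br | intermediate (not isolated)
6 | 2,4-dimethoxy-6-pentylbenzoic acid | CCCCCc1cc(OC)cc(OC)c1C(=O)O | intermediate
7 | methyl orsellinate (methyl 2,4-dihydroxy-6-methylbenzoate) | Cc1cc(O)cc(O)c1C(=O)OC | starting material
8 | methyl 2-hydroxy-6-methyl-4-(tetrahydro-2H-pyran-2-yloxy)benzoate (racemic) | Cc1cc(OC2CCCCO2)cc(O)c1C(=O)OC | intermediate
9 | methyl 2-methoxy-6-methyl-4-(tetrahydro-2H-pyran-2-yloxy)benzoate (racemic) | Cc1cc(OC2CCCCO2)cc(OC)c1C(=O)OC | intermediate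
10 | 1-bromohexane | CCCCCCBr | starting material
11 | methyl 2-(lithiomethyl)-6-methoxy-4-(tetrahydro-2H-pyran-2-yloxy)benzoate (racemic) | [Li]Cc1cc(OC2CCCCO2)cc(OC)c1C(=O)OC | intermediate (not isolated)
12 | methyl 2-heptyl-6-methoxy-4-(tetrahydro-2H-pyran-2-yloxy)benzoate (racemic) | CCCCCCCc1cc(OC2CCCCO2)cc(OC)c1C(=O)OC | intermediate
13 | potassium 2-heptyl-6-methoxy-4-(tetrahydro-2H-pyran-2-yloxy)benzoate (racemic) | CCCCCCCc1cc(OC2CCCCO2)cc(OC)c1C(=O)[O-].[K+] | intermediate (not isolated)
14 | 2-heptyl-4-hydroxy-6-methoxybenzoic acid | CCCCCCCc1cc(O)cc(OC)c1C(=O)O | intermediate
15 | benzyl 2-heptyl-4-hydroxy-6-methoxybenzoate | CCCCCCCc1cc(O)cc(OC)c1C(=O)OCc1ccccc1 | intermediate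
16 | 2,4-dimethoxy-6-pentylbenzoic trifluoroacetic anhydride | CCCCCc1cc(OC)cc(OC)c1C(=O)OC(=O)C(F)(F)F | intermediate (not isolated)
17 | benzyl 4-(2,4-dimethoxy-6-pentylbenzoyloxy)-2-heptyl-6-methoxybenzoate | CCCCCCCc1cc(OC(=O)c2c(CCCCC)cc(OC)cc2OC)cc(OC)c1C(=O)OCc1ccccc1 | intermediate
18 | 4-(2,4-dimethoxy-6-pentylbenzoyloxy)-2-heptyl-6-methoxybenzoic acid | CCCCCCCc1cc(OC(=O)c2c(CCCCC)cc(OC)cc2OC)cc(OC)c1C(=O)O | target

## Step count and least certain steps

Total step count: 8. Longest linear sequence: 7 steps (steps 2 to 8, from 7); the ring A branch is a single step (step 1) that joins at step 7.

Step 1 (key step). Several processes could erode it: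
- lithiation between the two methoxy groups, which would only give a fluoro acid after carboxylation;
- capture of the aryne by the aryllithium instead of the Grignard reagent, leading to biaryls;
- hydride transfer from the β-C–H bonds of the alkyl Grignard reagent to the aryne;
- carry-over of butyl if any n-BuLi survives the metalation.

Fallback: set out from 1, keep lithio species 3 cold and carboxylate it at once (CO2, −78 °C) to 2-fluoro-4,6-dimethoxybenzoic acid F1, which can be purified by crystallisation. Then displace the fluoride ortho to the carboxylate with 2 (3 equiv, THF, 0 °C → rt) and acidify to come back to the route at 6. This is a carboxylate-directed nucleophilic aromatic substitution of the kind known for unprotected 2-fluorobenzoic acids, in which fluoride should leave in preference to methoxide. It makes the same two bonds in the reverse order and avoids a free aryne.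

Step 4. The likely failure is Claisen-type self-condensation of the lateral anion with the ester of unreacted 9, together with slow SN2 on the unactivated primary bromide so that the anion decays on warming. Fallback: set out from 9 and saponify it (KOH, DMSO/H2O, 90 °C; buffered acidification to keep the acetal) to 2-methoxy-6-methyl-4-(tetrahydro-2H-pyran-2-yloxy)benzoic acid F2. Convert F2 with LiN(iPr)2 (2.3 equiv, THF, 0 °C) into its dilithio derivative F3, in which the carboxylate cannot be attacked. Alkylate F3 with 10 to give lithium 2-heptyl-6-methoxy-4-(tetrahydro-2H-pyran-2-yloxy)benzoate F4, and apply the aqueous HCl/THF treatment of step 5 to come back at 14.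

Step 5. Hydrolysis of the doubly ortho-substituted ester may be incomplete, and the electron-rich hydroxy acid may lose carbon dioxide during the acidic unmasking. Fallback: set out from 13 and acidify only to about pH 5 to isolate 2-heptyl-6-methoxy-4-(tetrahydro-2H-pyran-2-yloxy)benzoic acid F5. Benzylate it (BnBr, K2CO3, DMF) to benzyl 2-heptyl-6-methoxy-4-(tetrahydro-2H-pyran-2-yloxy)benzoate F6, then remove the acetal by transacetalisation (PPTS, MeOH, rt) to come back at 15. The free hydroxy acid is then never handled and the benzylation needs no chemoselectivity, at the cost of one step.

Step 7. The acylium ion may acylate the electron-rich ring B at carbon (Friedel–Crafts) in competition with O-acylation, the phenol may be held up as its trifluoroacetate, and 6 may protodecarboxylate in the acidic medium. Fallback: set out from 6 and convert it with oxalyl chloride and catalytic DMF in CH2Cl2 into 2,4-dimethoxy-6-pentylbenzoyl chloride F7. Deprotonate 15 with NaH in THF to the sodium phenoxide F8 (sodium 4-(benzyloxycarbonyl)-3-heptyl-5-methoxyphenolate) and combine the two to come back at 17. This replaces the acid-mediated acylium path with a base-mediated acyl substitution by a strong oxygen nucleophile.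

## Further compounds

F1 | step 1 | 2-fluoro-4,6-dimethoxybenzoic acid | COc1cc(F)c(C(=O)O)c(OC)c1
F2 | step 4 | 2-methoxy-6-methyl-4-(tetrahydro-2H-pyran-2-yloxy)benzoic acid (racemic) | Cc1cc(OC2CCCCO2)cc(OC)c1C(=O)O
F3 | step 4 | lithium 2-(lithiomethyl)-6-methoxy-4-(tetrahydro-2H-pyran-2-yloxy)benzoate (racemic) | [Li]Cc1cc(OC2CCCCO2)cc(OC)c1C(=O)O[Li]
F4 | step 4 | lithium 2-heptyl-6-methoxy-4-(tetrahydro-2H-pyran-2-yloxy)benzoate (racemic) | CCCCCCCc1cc(OC2CCCCO2)cc(OC)c1C(=O)[O-].[Li+]
F5 | step 5 | 2-heptyl-6-methoxy-4-(tetrahydro-2H-pyran-2-yloxy)benzoic acid (racemic) | CCCCCCCc1cc(OC2CCCCO2)cc(OC)c1C(=O)O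
F6 | step 5 | benzyl 2-heptyl-6-methoxy-4-(tetrahydro-2H-pyran-2-yloxy)benzoate (racemic) | CCCCCCCc1cc(OC2CCCCO2)cc(OC)c1C(=O)OCc1ccccc1
F7 | step 7 | 2,4-dimethoxy-6-pentylbenzoyl chloride | CCCCCc1cc(OC)cc(OC)c1C(=O)Cl
F8 | step 7 | sodium 4-(benzyloxycarbonyl)-3-heptyl-5-methoxyphenolate | CCCCCCCc1cc([O-])cc(OC)c1C(=O)OCc1ccccc1.[Na+]
A1 | alternative 1 | benzyl 2-diazo-4-methylidene-3-oxoundecanoate | CCCCCCCC(=C)C(=O)C(=[N+]=[N-])C(=O)OCc1ccccc1
A2 | alternative 1 | methoxyethyne | COC#C
A3 | alternative 1 | benzyl 2-heptyl-4-hydroxy-6-methoxybenzoate | CCCCCCCc1cc(O)cc(OC)c1C(=O)OCc1ccccc1
A4 | alternative 2 | 6-(2,4-dioxononyl)-2,2-dimethyl-4H-1,3-dioxin-4-one | CCCCCC(=O)CC(=O)CC1=CC(=O)OC(C)(C)O1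
A5 | alternative 2 | benzyl 2-heptyl-6-methoxy-4-(3,5,7-trioxododecanoyloxy)benzoate | CCCCCCCc1cc(OC(=O)CC(=O)CC(=O)CC(=O)CCCCC)cc(OC)c1C(=O)OCc1ccccc1
A6 | alternative 2 | benzyl 4-(2,4-dihydroxy-6-pentylbenzoyloxy)-2-heptyl-6-methoxybenzoate | CCCCCCCc1cc(OC(=O)c2c(CCCCC)cc(O)cc2O)cc(OC)c1C(=O)OCc1ccccc1
A7 | alternative 3 | methyl 4-methoxy-2-oxo-6-pentyl-2H-pyran-5-carboxylate | CCCCCc1oc(=O)cc(OC)c1C(=O)OC
A8 | alternative 3 | 1,1-dimethoxyethene | C=C(OC)OC
A9 | alternative 3 | methyl 2,4-dimethoxy-6-pentylbenzoate | CCCCCc1cc(OC)cc(OC)c1C(=O)OC
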